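**Assumption:** the target, dihydrocurcumin, has no stereocentre. I read "single enantiomer" as the single geometric and tautomeric form drawn, with a 6E styryl alkene and a 4Z hydrogen-bond-chelated enol.

## Retrosynthetic overview
1. I avoid the boron-templated (Pabon) condensation of vanillin with a β-diketone, and I avoid partial hydrogenation of curcumin.
2. Key disconnection: the aryl–CH2 bond of the saturated arm is cut, giving vinyl carbinol 3 and 4-iodoguaiacol 4. One Heck arylation/redox-relay step forms that bond, leaves the arm saturated and turns the carbinol into the second carbonyl of the β-diketone.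
3. Carbinol 3 comes from a protecting-group-free aldol between dilithiated dehydrozingerone 1 and acrolein 2.
4. The E-alkene is bought in 1 and is never touched. The Z-enol is the thermodynamic, chelated tautomer.
5. No ring is formed, because both arenes are purchased intact.

## Route

**Step 1**
- Reactants: 1, dehydrozingerone, (E)-4-(4-hydroxy-3-methoxyphenyl)but-3-en-2-one; 2, acrolein
- Product: 3, (E)-5-hydroxy-1-(4-hydroxy-3-methoxyphenyl)hepta-1,6-dien-3-one (racemic at C5)
- Conditions: LDA (2.2 equiv), THF–DMPU (10:1), −78 °C, 1 h; then 2 (1.3 equiv), −78 °C, 30 min; AcOH quench at −78 °C
- Reagents that add atoms: acrolein (2), C=CC=O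
- Why: This is a kinetic lithium-enolate (dianion) aldol addition in which the first equivalent of base gives the phenoxide, the second can only remove an α′-CH3 proton (there are no γ-H) to give the cross-conjugated enolate, that enolate adds 1,2 to the reactive enal at −78 °C as in gingerol-type dianion aldols, the E-alkene of 1 is carried through, and the new carbinol centre is left racemic because Step 2 destroys it.

**Step 2**
- Reactants: 3, (E)-5-hydroxy-1-(4-hydroxy-3-methoxyphenyl)hepta-1,6-dien-3-one; 4, 4-iodo-2-methoxyphenol
- Product: 5, (4Z,6E)-5-hydroxy-1,7-bis(4-hydroxy-3-methoxyphenyl)hepta-4,6-dien-3-one (target)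
- Conditions: 4 (1.1 equiv), Pd(OAc)2 (5 mol %), n-Bu4NCl (1 equiv), NaHCO3 (2.5 equiv), degassed DMF, Ar, 50 °C, 12–24 h; aq citric acid work-up (pH 4–5)
- Reagents that add atoms: 4-iodo-2-methoxyphenol (4), COc1cc(I)ccc1O, which delivers the aryl group with loss of HI
- Why: This is a Mizoroki–Heck arylation of a secondary allylic alcohol with redox relay (Melpolder–Heck/Chalk–Magennis reaction, Jeffery conditions) in which ArPdI inserts into the terminal vinyl group much faster than into the β-aryl enone and places the aryl on the CH2 terminus, β-hydride elimination takes the carbinol C–H to give an enol that tautomerises irreversibly to the ketone, the resulting β-diketone settles as the styryl-conjugated, H-bond-chelated Z-enol, the E-alkene is untouched, the racemic centre is erased, and weak insoluble NaHCO3 tolerates the free phenols while limiting E1cB dehydration.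

Mass balance: C14H16O4 (3) + C7H7IO2 (4) − HI = C21H22O6 (5).

## Compound list
| No. | Name | SMILES | Role |
|---|---|---|---|
| 1 | Dehydrozingerone, (E)-4-(4-hydroxy-3-methoxyphenyl)but-3-en-2-one | COc1cc(/C=C/C(C)=O)ccc1O | starting material |
| 2 | Acrolein | C=CC=O | starting material |
| 3 | (E)-5-Hydroxy-1-(4-hydroxy-3-methoxyphenyl)hepta-1,6-dien-3-one (racemic) | COc1cc(/C=C/C(=O)CC(O)C=C)ccc1O | intermediate |
| 4 | 4-Iodo-2-methoxyphenol | COc1cc(I)ccc1O | starting material |
| 5 | (4Z,6E)-5-Hydroxy-1,7-bis(4-hydroxy-3-methoxyphenyl)hepta-4,6-dien-3-one (dihydrocurcumin) | COc1cc(/C=C/C(O)=C/C(=O)CCc2ccc(O)c(OC)c2)ccc1O | target |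

## Summary
- Total step count: 2
- Longest linear sequence: 2

## Most likely failures
The route has only two steps, so I rank three failure points across them.

1. **Step 2, relay selectivity.**
   - Failure: β-H elimination may occur at the benzylic side and give the styrenyl carbinol. Alternatively, Pd–H may simply isomerise 3 to the ethyl diketone.
   - Fallback: separate the C–C bond formation from the redox change.
     - Make the (1E,6E)-styrenyl carbinol on purpose by cross-metathesis of 3 with commercial 2-methoxy-4-vinylphenol (Hoveyda–Grubbs II).
     - Isomerise it with an inner-sphere catalyst, either a cationic Rh(I)–dppe solvate or CpRu(PPh3)2Cl/Et3NHPF6.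
     - The transient oxidised species is metal-hydride-bound curcumin, which is symmetrical, so hydride return to either enone gives 5.
     - With an inner-sphere catalyst that keeps the hydride on the substrate, the single internal H2 equivalent prevents over-reduction.

2. **Step 1, unprotected dianion aldol.**
   - Failure: the dilithio species may be insoluble, acrolein may polymerise, or the product may undergo retro-aldol or dehydration during isolation.
   - Fallback: switch to a silyl/Lewis-acid approach.
     - Treat 1 with TBSOTf (2.2 equiv)/Et3N to give the aryl-TBS 2-silyloxydiene in one pot.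
     - Run a BF3·OEt2 Mukaiyama aldol with acrolein.
     - Carry the aryl TBS ether through the Heck relay and remove it last with Et3N·3HF. This adds two steps.

3. **Step 2, survival of substrate and catalyst.**
   - Failure: 3 may suffer E1cB dehydration, or oxa-Michael closure to a tetrahydropyranone, in warm basic DMF. The β-diketone product may also sequester Pd.
   - Fallback: reverse both the redox order and the polarity.
     - Oxidise the allylic alcohol of 3 with MnO2 to the vinyl β-diketone.
     - Add the arene as a nucleophile by Rh(I)-catalysed Hayashi–Miyaura conjugate addition of commercial 4-hydroxy-3-methoxyphenylboronic acid pinacol ester in near-neutral aqueous dioxane.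
     - This addition favours the unsubstituted vinyl ketone over the β-aryl enone.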